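In the first seconds of these flasks the precatalyst must open before any left-handed product can form.

    coupling partner + catalyst + left-handed substrate → catalyst + left-handed product (k1 = 3400 L² mol⁻² s⁻¹, Ea1 = 23.0 kJ mol⁻¹)
    coupling partner + catalyst + right-handed substrate → catalyst + right-handed product (k2 = 1100 L² mol⁻² s⁻¹, Ea2 = 36.0 kJ mol⁻¹)
    left-handed substrate ⇌ right-handed substrate (k3 = 0.033 s⁻¹, Ea3 = 87.0 kJ mol⁻¹)
    2 catalyst ⇌ resting dimer, settled at all times (K4 = 7.6 × 10⁵ L mol⁻¹, ΔH4 = −34.0 kJ mol⁻¹)
    catalyst + added ligand ⇌ idle complex, settled at all times (K5 = 9500 L mol⁻¹, ΔH5 = −2.00 kJ mol⁻¹)
    precatalyst ⇌ catalyst (K6 = 1.9, k6 = 0.19 s⁻¹, Ea6 = 71.0 kJ mol⁻¹, ΔH6 = −40.0 kJ mol⁻¹)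
    (constants at 20 °C)

| flask | left-handed substrate | coupling partner | precatalyst | added ligand | right-handed substrate | temperature | time | remark |
|---|---|---|---|---|---|---|---|---|
| west | 0.24 M | 0.720 M | 0.14 mM | 0.30 mM | 0.24 M | 50 °C | 25 s |  |
| north-west | 0.24 M | 0.720 M | 0.14 mM | 0.30 mM | 0.24 M |  | 25 s | at 50 °C until 5.0 s, from then on at −10 °C |
| south-east | 0.24 M | 0.720 M | 0.14 mM | 0.30 mM | 0.24 M | 20 °C | 25 s |  |
| east | 0.24 M | 0.720 M | 0.14 mM | 0.30 mM | 0.24 M | −10 °C | 25 s |  |

1. which flask leads in amount of left-handed product, in percent of the left-handed substrate and right-handed substrate together charged ("all alike" within 1.5 percentage points) (west / north-west / south-east / east / all alike)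
2. how much left-handed product is there at the end, in percent of the left-handed substrate and right-handed substrate together charged: west
3. how much left-handed product is there at the end, in percent of the left-handed substrate and right-handed substrate together charged: north-west
4. how much left-handed product is there at the end, in percent of the left-handed substrate and right-handed substrate together charged: south-east
5. how much left-handed product is there at the end, in percent of the left-handed substrate and right-handed substrate together charged: east

- catalyst is single-handed; left-handed substrate and right-handed substrate are mirror images of each other, charged as a racemate, each of them at the stated concentration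
- where a step has two of a species, its rate is k times that concentration squared, and two are used at each turn
- constants are those at 20 °C; use the activation energies and enthalpies for any other temperature

We draw the curve of left-handed product in north-west. At 50 °C the precatalyst opens with a lifetime of

lag = 0.352 s

This is far shorter than the hot window of 5.0 s, so the curve leaves zero almost at once. We then treat the fast balances as holding, with these constants at 50 °C:

precatalyst: 0.414
dimer: 2.08 × 10⁵ L mol⁻¹
idle complex: 8800 L mol⁻¹

We take the added ligand at its charge and count two catalysts in each dimer. The forms must add up to the charge, and this quadratic gives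

[catalyst] = 0.0125 mM

The coupling constants at 50 °C are 8160 L² mol⁻² s⁻¹ for the left-handed substrate and 4330 L² mol⁻² s⁻¹ for the right-handed one. So the curve starts with the slope

17.6 mM s⁻¹

We treat the coupling partner as constant, which makes the loss pseudo-first-order. The two substrates then form one pool that is lost with the mean constant:

τ = 17.8 s

Interconversion evens the pool out with a lifetime of 0.551 s, far shorter than τ. So the product share is the selectivity:

share = 65.3 %

The carried quantity is

n = 0.280

This is the hot count: the number of pool lifetimes that fit inside the hot window.

At 5.0 s the curve has its knee. At −10 °C the precatalyst opens with a lifetime of 146 s, longer than the remaining 20.0 s, so we hold it at its hot level. The dimer constant rises to 3.73 × 10⁶ L mol⁻¹ and the idle-complex constant to 10400 L mol⁻¹. That leaves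

[catalyst] = 0.00357 mM

The left-handed substrate now has a lifetime of 335 s. The remaining time is 0.0597 of such lifetimes, less than the hot count, so the curve bends into a shallow tail. We let that small gain offset the lag and the falling coupling partner, and we commit for north-west to

share × (1 − exp(−n)) = 16.0 %

West stays hot, so its count is 1.40, and the same formula, with the coupling partner held at its charge, gives 49.2 %. That is more than our north-west figure, so we expect west to lead. We did not reckon south-east or east.

The forecast names west, with 41 % in west, 15.5 % in north-west, 17 % in south-east and 1 % in east, on the ground that “the flask behaves as a dynamic kinetic resolution”.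

The simulation gives west in the lead, with 41.8 % in west, 16.3 % in north-west, 16.9 % in south-east and 0.958 % in east.

Our north-west figure stands 0.30 percentage points below the simulated one. East shows what a count of lifetimes measures. Of the two runs we hold on east, the larger single effect on its left-handed product is the reading at 25 s and not at 250 s: the later reading is 20.5 % against 0.958 %. Taking the resting dimer away at 25 s gives 2.83 %, which is one part of the shortfall.

Take a neighbour of north-west charged with 2.9 M of coupling partner. Its lifetime shortens to 4.43 s, its hot count is 1.13, and the same formula gives 44.2 %. The simulation gives 44.2 %.

The numbers come from no measurement; the run is a simulation.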